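The plan rests on cutting the C4–C4a bond of ring C. In the open-chain precursor, ring A is a phloroglucinol triether with the geranyl chain on C8. C4a is therefore the only unsubstituted carbon ortho to O1, and it is activated by O1 and the C5 oxygen (ortho) and by the C7 oxygen (para). The acyl trifluoroacetate of a (2R,3R)-3-aryloxy-2-(allyloxycarbonyloxy)-3-(4-acetoxyphenyl)propanoic acid should close ring C in one cold acylation without a Lewis acid, with both stereocentres already in place. C3 comes from an asymmetric dihydroxylation and C2 from a Mitsunobu inversion. Three allyl-based groups and one aryl acetate then leave together in a single final step.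

Key step: step 8

Remarks on the chemistry
- Flavonoid numbering (O1, C2, C3, C4, C4a, C5–C8, C8a, primed ring B) is also used for the open-chain compounds. Geranyl = (2E)-3,7-dimethylocta-2,6-dien-1-yl. Alloc = allyloxycarbonyl. NMO = N-methylmorpholine N-oxide. DIAD = diisopropyl azodicarboxylate. (DHQ)2PHAL = hydroquinine 1,4-phthalazinediyl diether.
- Assumption: (E)-4-acetoxycinnamic acid is taken as a catalogue compound.
- Protecting-group logic:
  - The acid is masked as a tert-butyl ester, which is removed without base or nucleophile.
  - O3 (carbonate) and O4' (acetate) carry electron-withdrawing groups, while O5 and O7 stay ethers.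
  - Every alkene-bearing group enters only after the dihydroxylation.

Step 1
Reactants: 1 phloroglucinol; 2 allyl bromide
Product: 3 3,5-bis(allyloxy)phenol
Conditions: 2 (2.0 equiv), K2CO3 (2.2 equiv), DMF, rt; chromatography
Reagents that add atoms: none
Why: Williamson etherification: K2CO3 in DMF favours O- over C-allylation of the phenolate, two equivalents of halide should make the diether the main member of a statistical mixture, and the mono-, di- and triethers differ enough in polarity to be separated, the monoether being recycled.

Step 2
Reactants: 3 3,5-bis(allyloxy)phenol; 4 geranyl bromide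
Product: 6 3,5-bis(allyloxy)-2-geranylphenol, via sodium phenolate 5 (not isolated)
Conditions: NaH (1.0 equiv), toluene, 0 °C; then 4 (0.9 equiv), rt
Reagents that add atoms: sodium hydride, [Na+].[H-] (its sodium is carried only by intermediate 5)
Why: Ortho C-alkylation of a phenolate ion pair: in toluene the undissociated sodium salt keeps its oxygen covered by the cation, which also assists departure of bromide, so the primary allylic carbon of 4 should be delivered by SN2 to one of the two equivalent carbons ortho to the oxygen rather than to the para carbon between the two ethers, without allylic transposition and with the E alkene intact, and tautomerisation restores the phenol.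

Step 3
Reactants: 7 (E)-4-acetoxycinnamic acid
Product: 8 tert-butyl (E)-4-acetoxycinnamate
Conditions: t-BuOC(=NH)CCl3 (2 equiv), CH2Cl2–THF, rt
Reagents that add atoms: tert-butyl 2,2,2-trichloroacetimidate, CC(C)(C)OC(=N)C(Cl)(Cl)Cl
Why: O-alkylation of a carboxylic acid by a trichloroacetimidate: the acid itself protonates the imidate, which hands over the tert-butyl group under essentially neutral conditions that leave the aryl acetate untouched.

Step 4
Reactants: 8 tert-butyl (E)-4-acetoxycinnamate
Product: 9 tert-butyl (2R,3S)-3-(4-acetoxyphenyl)-2,3-dihydroxypropanoate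
Conditions: K2OsO2(OH)4 (0.5 mol %), hydroquinine 1,4-phthalazinediyl diether [(DHQ)2PHAL] (1 mol %), NMO (1.5 equiv), t-BuOH–H2O, rt, slow addition of 8; crystallisation
Reagents that add atoms: N-methylmorpholine N-oxide, C[N+]1([O-])CCOCC1; water, O
Why: Sharpless asymmetric dihydroxylation: OsO4 bound to the dihydroquinine ligand adds suprafacially to the face of the (E)-alkene that gives the (2R,3S)-syn-diol, so the ligand sets the future C3 in its final configuration and the future C2 in the opposite one, the cinnamate alkene is the only alkene present at this stage, and NMO serves as terminal oxidant because the usual K3Fe(CN)6–K2CO3 medium would hydrolyse the aryl acetate.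

Step 5
Reactants: 9 tert-butyl (2R,3S)-3-(4-acetoxyphenyl)-2,3-dihydroxypropanoate; 6 3,5-bis(allyloxy)-2-geranylphenol
Product: 10 tert-butyl (2R,3R)-3-(4-acetoxyphenyl)-3-[3,5-bis(allyloxy)-2-geranylphenoxy]-2-hydroxypropanoate
Conditions: PPh3, DIAD (1.2 equiv each), toluene–THF, 0 °C → rt
Reagents that add atoms: none
Why: Mitsunobu etherification: in syn-2,3-dihydroxy esters the more nucleophilic β-hydroxyl, here also benzylic, is the one turned into the oxyphosphonium ion, and the phenolate of 6 displaces it by SN2 with inversion (3S to 3R, the future C2), while the electron-poor 4-acetoxyphenyl ring and the weakly polar solvent hold back ionisation and internal closure would have to give a strained cis-glycidate.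

Step 6
Reactants: 10 tert-butyl (2R,3R)-3-(4-acetoxyphenyl)-3-[3,5-bis(allyloxy)-2-geranylphenoxy]-2-hydroxypropanoate
Product: 11 tert-butyl (2R,3R)-3-(4-acetoxyphenyl)-2-(allyloxycarbonyloxy)-3-[3,5-bis(allyloxy)-2-geranylphenoxy]propanoate
Conditions: allyl chloroformate (1.5 equiv), pyridine (5 equiv), CH2Cl2, 0 °C → rt
Reagents that add atoms: allyl chloroformate, C=CCOC(=O)Cl
Why: Carbonate formation from a chloroformate at the only free hydroxyl, in which pyridine is too weak a base to enolise the ester or expel the aryloxide, so neither stereocentre is touched, and no acyl-transfer catalyst is added that could shuffle the aryl acetate.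

Step 7
Reactants: 11 tert-butyl (2R,3R)-3-(4-acetoxyphenyl)-2-(allyloxycarbonyloxy)-3-[3,5-bis(allyloxy)-2-geranylphenoxy]propanoate
Product: 13 (2R,3R)-3-(4-acetoxyphenyl)-2-(allyloxycarbonyloxy)-3-[3,5-bis(allyloxy)-2-geranylphenoxy]propanoic acid, via trimethylsilyl ester 12 (not isolated)
Conditions: TMSOTf (3 equiv), 2,6-lutidine (4.5 equiv), CH2Cl2, 0 °C → rt; then aq. NaH2PO4
Reagents that add atoms: trimethylsilyl trifluoromethanesulfonate, C[Si](C)(C)OS(=O)(=O)C(F)(F)F (its silyl group is carried only by intermediate 12)
Why: Silyl-triflate-mediated cleavage of a tert-butyl ester: silylation of the ester carbonyl triggers loss of the tert-butyl group, lutidine takes up the proton so that it leaves as 2-methylpropene and no free acid meets the geranyl alkenes or ring A, and the silyl ester hydrolyses on the mildly acidic work-up, a base-free sequence that avoids β-elimination of the aryloxide and spares the acetate, the carbonate and the allyl ethers.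

Step 8
Reactants: 13 (2R,3R)-3-(4-acetoxyphenyl)-2-(allyloxycarbonyloxy)-3-[3,5-bis(allyloxy)-2-geranylphenoxy]propanoic acid
Product: 15 (2R,3R)-4'-O-acetyl-5,7-di-O-allyl-3-O-(allyloxycarbonyl)-8-geranylaromadendrin, via acyl trifluoroacetate 14 (not isolated)
Conditions: (CF3CO)2O (1.2 equiv), CH2Cl2 (0.02 M), −20 → 0 °C; cold aq. NaHCO3
Reagents that add atoms: trifluoroacetic anhydride, O=C(OC(=O)C(F)(F)F)C(F)(F)F (its trifluoroacetyl group is carried only by intermediate 14)
Why: Trifluoroacetic anhydride converts acid 13 into acyl trifluoroacetate 14, whose acyl carbon (the future C4) is attacked by C4a to give an arenium ion that rearomatises by loss of a proton, that is an intramolecular Friedel–Crafts acylation of the kind long used to turn 3-aryloxypropanoic acids into chroman-4-ones. Ring C closes as a six-membered ring by 6-exo-trig attack on the acyl carbon, the carbonyl oxygen remaining outside the ring. No stereocentre is created: C2 and C3 arrive from steps 5 and 4, and if C3, which is α to the activated carbonyl, should epimerise, the untouched C2 centre directs re-equilibration of the ketone to the more stable 2,3-trans (2R,3R) arrangement. Regioselectivity comes from the substrate, since the short tether from O1 reaches only the two ortho carbons, C8 is blocked by the geranyl group, and C4a is activated by O1 and the C5 oxygen (ortho) and the C7 oxygen (para). Chemoselectivity for the arene over the two trisubstituted alkenes rests on these donors and on the intramolecular setting, which allow high dilution, sub-zero temperature, barely more than one equivalent of anhydride and no Lewis acid, so that the trifluoroacetic acid released stays too dilute to protonate the chain and little anhydride is left to acylate C6. Decarbonylation of the acyl donor to an oxocarbenium ion is held back because O3 bears a carbonate and not an ether, the 4'-acetate keeps the benzylic C2–O1 bond from ionising, and allyl ethers, carbonate and acetate all tolerate the acid.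

Step 9
Reactants: 15 (2R,3R)-4'-O-acetyl-5,7-di-O-allyl-3-O-(allyloxycarbonyl)-8-geranylaromadendrin
Product: 16 (2R,3R)-8-geranylaromadendrin (CNP0187235.1)
Conditions: Pd(PPh3)4 (10 mol %), morpholine (20 equiv), degassed THF–MeOH, rt, under argon; pH 5 buffer work-up
Reagents that add atoms: none
Why: Tsuji–Trost-type deallylation: zerovalent palladium ionises the two aryl allyl ethers (good leaving groups now that they stand ortho and para to the C4 ketone) and the allyl carbonate, which loses CO2, morpholine traps the π-allylpalladium units faster than ring A can, and the same excess amine in methanol removes the aryl acetate by aminolysis, so all four groups should go under weakly basic, oxygen-free conditions that neither open ring C nor epimerise C2 and C3 nor touch the geranyl chain.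

Compound list
1 | phloroglucinol (benzene-1,3,5-triol) | Oc1cc(O)cc(O)c1 | starting material
2 | allyl bromide | C=CCBr | starting material
3 | 3,5-bis(allyloxy)phenol | Oc1cc(OCC=C)cc(OCC=C)c1 | intermediate
4 | geranyl bromide, (2E)-1-bromo-3,7-dimethylocta-2,6-diene | CC(C)=CCC/C(C)=C/CBr | starting material
5 | sodium 3,5-bis(allyloxy)phenolate (not isolated) | [Na+].[O-]c1cc(OCC=C)cc(OCC=C)c1 | intermediate
6 | 3,5-bis(allyloxy)-2-geranylphenol | CC(C)=CCC/C(C)=C/Cc1c(O)cc(OCC=C)cc1OCC=C | intermediate
7 | (E)-4-acetoxycinnamic acid | CC(=O)Oc1ccc(/C=C/C(=O)O)cc1 | starting material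
8 | tert-butyl (E)-4-acetoxycinnamate | CC(=O)Oc1ccc(/C=C/C(=O)OC(C)(C)C)cc1 | intermediate
9 | tert-butyl (2R,3S)-3-(4-acetoxyphenyl)-2,3-dihydroxypropanoate | O[C@@H](c1ccc(OC(C)=O)cc1)[C@@H](O)C(=O)OC(C)(C)C | intermediate
10 | tert-butyl (2R,3R)-3-(4-acetoxyphenyl)-3-[3,5-bis(allyloxy)-2-geranylphenoxy]-2-hydroxypropanoate | CC(C)=CCC/C(C)=C/Cc1c(OCC=C)cc(OCC=C)cc1O[C@H](c1ccc(OC(C)=O)cc1)[C@@H](O)C(=O)OC(C)(C)C | intermediate
11 | tert-butyl (2R,3R)-3-(4-acetoxyphenyl)-2-(allyloxycarbonyloxy)-3-[3,5-bis(allyloxy)-2-geranylphenoxy]propanoate | CC(C)=CCC/C(C)=C/Cc1c(OCC=C)cc(OCC=C)cc1O[C@H](c1ccc(OC(C)=O)cc1)[C@@H](OC(=O)OCC=C)C(=O)OC(C)(C)C | intermediate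
12 | trimethylsilyl (2R,3R)-3-(4-acetoxyphenyl)-2-(allyloxycarbonyloxy)-3-[3,5-bis(allyloxy)-2-geranylphenoxy]propanoate (not isolated) | CC(C)=CCC/C(C)=C/Cc1c(OCC=C)cc(OCC=C)cc1O[C@H](c1ccc(OC(C)=O)cc1)[C@@H](OC(=O)OCC=C)C(=O)O[Si](C)(C)C | intermediate
13 | (2R,3R)-3-(4-acetoxyphenyl)-2-(allyloxycarbonyloxy)-3-[3,5-bis(allyloxy)-2-geranylphenoxy]propanoic acid (precursor of the key step) | CC(C)=CCC/C(C)=C/Cc1c(OCC=C)cc(OCC=C)cc1O[C@H](c1ccc(OC(C)=O)cc1)[C@@H](OC(=O)OCC=C)C(=O)O | intermediate
14 | mixed anhydride of 13 with trifluoroacetic acid (not isolated) | CC(C)=CCC/C(C)=C/Cc1c(OCC=C)cc(OCC=C)cc1O[C@H](c1ccc(OC(C)=O)cc1)[C@@H](OC(=O)OCC=C)C(=O)OC(=O)C(F)(F)F | intermediate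
15 | (2R,3R)-4'-O-acetyl-5,7-di-O-allyl-3-O-(allyloxycarbonyl)-8-geranylaromadendrin (product of the key step) | CC(C)=CCC/C(C)=C/Cc1c(OCC=C)cc(OCC=C)c2c1O[C@H](c1ccc(OC(C)=O)cc1)[C@@H](OC(=O)OCC=C)C2=O | intermediate
16 | (2R,3R)-8-geranylaromadendrin, (2R,3R)-8-[(2E)-3,7-dimethylocta-2,6-dien-1-yl]-3,5,7-trihydroxy-2-(4-hydroxyphenyl)chroman-4-one | CC(C)=CCC/C(C)=C/Cc1c(O)cc(O)c2c1O[C@H](c1ccc(O)cc1)[C@@H](O)C2=O | target

Total step count: 9.
Longest linear sequence: 7 steps (7 to 16 through steps 3–9). The ring A branch, steps 1 and 2 followed by 5–9, is equally long.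

Steps most likely to fail

Step 8.
- What may go wrong:
  - The acid liberated during the closure may protonate the trisubstituted alkenes of the chain and start cation–olefin cyclisation.
  - Surplus anhydride may trifluoroacetylate C6.
  - The carbonate oxygen may capture the activated acyl carbon, so that acyl transfer to C4a stalls.
- Fallback: an iminium electrophile replaces the acyl electrophile, and a hindered base is present throughout, so no free Brønsted acid is ever formed.
  - Setting out from 13, coupling with one equivalent of morpholine (N-(3-dimethylaminopropyl)-N'-ethylcarbodiimide hydrochloride, CH2Cl2, 0 °C) should give the morpholine amide F1. The single equivalent of amine is consumed by the activated acid long before it can attack the aryl acetate.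
  - Tf2O with 2,6-di-tert-butyl-4-methylpyridine (CH2Cl2, −78 → 0 °C) turns the amide into its O-triflyl iminium ion.
  - C4a attacks this ion in a Vilsmeier–Haack-type closure to give the cyclic C4 iminium triflate F2.
  - Stirring with aqueous NaHCO3 hydrolyses F2 to ketone 15, where the route is rejoined.

Step 5.
- What may go wrong:
  - The wrong hydroxyl may be activated.
  - The neighbouring hydroxyl may displace the activated one internally.
  - The activated hydroxyl may be lost by elimination towards the unsaturated ester.
  - Acetyl may transfer from ring B to the phenolate.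
  - Partial ionisation may erode the inversion.
- Fallback: site selectivity is secured by a blocking group instead of by the innate preference of the diol.
  - Setting out from 9, acidity-guided acylation of the α-hydroxyl (allyl chloroformate, 1.0 equiv, Et3N, CH2Cl2, −78 °C) follows the same site preference as the well-known α-sulfonylation of threo-2,3-dihydroxy esters. It should give the 2-O-Alloc monocarbonate F3, whose only free hydroxyl is the benzylic one.
  - Mitsunobu etherification of F3 with 6 (PPh3, DIAD, toluene, 0 °C) then leads with inversion directly to 11, where the route is rejoined without a change in step count.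

Step 2.
- What may go wrong:
  - O-geranylation may compete.
  - Attack may occur at the para carbon between the two ethers.
  - Double alkylation may lower the throughput of the ring A fragment.
- Fallback: the order of C–C and C–O bond formation is reversed, so that the C-alkylation has no regiochemical choice.
  - Setting out from 1 and 4, alkylation in a protic medium (KOH, 1 equiv, H2O–MeOH, 0 °C → rt) should give 2-geranylphloroglucinol F4. The solvent solvates the phenolate oxygens, and all three ring carbons of 1 are equivalent.
  - Williamson etherification of F4 with 2 (2 equiv, K2CO3, acetone) should take first the unhindered hydroxyl para to the chain and then one of the two equivalent flanking hydroxyls.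
  - This comes back to the route at 6.

Further compounds
F1 | step 8 | morpholine amide of acid 13, 4-{(2R,3R)-3-(4-acetoxyphenyl)-2-(allyloxycarbonyloxy)-3-[3,5-bis(allyloxy)-2-geranylphenoxy]propanoyl}morpholine | CC(C)=CCC/C(C)=C/Cc1c(OCC=C)cc(OCC=C)cc1O[C@H](c1ccc(OC(C)=O)cc1)[C@@H](OC(=O)OCC=C)C(=O)N1CCOCC1
F2 | step 8 | cyclic C4 morpholin-4-ium-4-ylidene (iminium) triflate of 15 | CC(C)=CCC/C(C)=C/Cc1c(OCC=C)cc(OCC=C)c2c1O[C@H](c1ccc(OC(C)=O)cc1)[C@@H](OC(=O)OCC=C)C2=[N+]1CCOCC1.[O-]S(=O)(=O)C(F)(F)F
F3 | step 5 | tert-butyl (2R,3S)-3-(4-acetoxyphenyl)-2-(allyloxycarbonyloxy)-3-hydroxypropanoate | O[C@@H](c1ccc(OC(C)=O)cc1)[C@@H](OC(=O)OCC=C)C(=O)OC(C)(C)C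
F4 | step 2 | 2-geranylphloroglucinol, 2-[(2E)-3,7-dimethylocta-2,6-dien-1-yl]benzene-1,3,5-triol | CC(C)=CCC/C(C)=C/Cc1c(O)cc(O)cc1O
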